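## Structural features

The target is a 2,3,4-trisubstituted oxolane of the lariciresinol type: ring O1–C2–C3–C4–C5, with a 3,4,5-trimethoxyphenyl group on C2, a hydroxymethyl group on C3, a 3,4,5-trimethoxybenzyl group on C4 and an unsubstituted C5H2. Neither aryl ring is fused to the oxolane; one is bonded directly to C2, the other through the exocyclic methylene C7' on C4. C2, C3 and C4 are contiguous stereocentres, (2S,3R,4R): aryl and hydroxymethyl are trans, hydroxymethyl and benzyl are cis. The fragile elements are the O1–C2 bond (a benzylic ether of an electron-rich arene, open to acid ionisation and to hydrogenolysis), the six aryl methyl ethers (no boron or aluminium halides) and the free primary alcohol. The real difficulty is absolute control of a ring that carries no functional handle except the alcohol, together with the less stable 3,4-cis relation beside a 2,3-trans one. The key step exploits the fact that C2 is both benzylic and bonded to O1, while C5 can stand at the aldehyde level. A cyclopropane made of C2, C3 and C4 with the formyl carbon C5 on C4 is then a donor–acceptor system whose C2–C4 bond is primed to break and whose formyl oxygen becomes O1. Of the three cyclopropane stereocentres only C3 has to survive.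

## Logic of the disconnections

**15 to 14.** The O–H of the C3 hydroxymethyl group is exchanged for O–Si; no skeletal bond is cut. The alcohol must be masked, and made bulky, while the ring is built and C4 is set. The forward step only has to remove silicon with fluoride without touching O1–C2.

**14 to 13.** The C4–H and C5–H bonds are removed to give the C4=C5 enol ether. This deletes the C4 stereocentre and leaves a flat C4/C5 unit of the kind a ring expansion delivers. The forward hydrogenation must add from the face opposite the C3 substituent and must spare the benzylic O1–C2 bond.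

**13 to 12.** O1–C2 is cut and C2 is reconnected to C4, contracting the five-membered ring to the cyclopropane C2–C3–C4 with the formyl carbon on C4. This is the strategic cut: the donor aryl on C2 and the acceptor on C4 polarise exactly the bond that must break. The gain is that ring synthesis becomes a cyclopropanation, and that the configurations at C2 and C4 of 12 do not matter because both are erased. The demand is an acid mild enough to leave the enol ether and the silyl ether intact, and closure of the benzylic cation trans to the C3 substituent.

**12 to 9, through 11 and 10.** The formyl C–H is traced to a C–N bond (11) and the O–Si bond to O–H (10). The amide C–N bond is then cut and the carbonyl carbon reconnected to the hydroxymethyl oxygen (9). In 9 the two oxygenated carbons already differ (one acyl, one alkyl), so 12 is reached without having to tell two primary alcohols apart. The silyl group is chosen as tert-butyldiphenylsilyl, not a smaller one, for stability towards the Lewis acid and for a larger shield in the hydrogenation. The demand is amide formation at a carbonyl on a quaternary carbon, and silylation of 10 before it can relactonise.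

**9 to 8.** The two cyclopropane bonds at the quaternary carbon (C4–C2 and C4–C3) are cut, giving a carbene carbon tethered through the ester to an E alkene. One catalytic step then creates all three ring stereocentres: tether and alkene geometry fix the relative configuration, the catalyst the absolute one. The demand is that a carbene with benzylic β-hydrogens adds to the alkene faster than it undergoes 1,2-hydride shift.

**8 to 7.** The C=N2 group is traced to a C–H/C–acetyl pair. A plain ester α-carbon does not accept a diazo group from a sulfonyl azide, whereas an acetoacetate does and loses its acetyl group in the same operation. The demand is clean deacylation without touching the allylic ester.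

**7 to 5 and 6.** The bond between the α-carbon and the benzylic CH2 (C4–C7') is cut. This joins the two aryl halves convergently at an acidic carbon. The demand is mono-C-alkylation.

**5 to 2 and 3, through 4.** The ester C–O bond is cut. Acetoacetylation under neutral thermal conditions suits the ionisable, electron-rich cinnamyl alcohol. The demand is a temperature below that of the Carroll rearrangement.

**2 to 1.** The allylic alcohol is traced to the commercial conjugated ester by a redox adjustment; the E geometry is bought, not made. The demand is 1,2-reduction only.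

## Other disconnections considered

**Alternative 1:** The cut removes O1–C2, C3–C4 and the bond from C7' to its aryl ring at once, leaving the benzylidene malonate A1, prop-2-yn-1-ol A2 and the aryl iodide A3.
- Forward step: the alkoxide of A2 would add to A1 (O1–C2). The malonate anion would then attack the alkyne bound to the arylpalladium iodide (divalent palladium, from A3 and Pd(PPh3)4, zerovalent palladium) to form C3–C4. Reductive elimination would join C7' to the aryl ring and give the oxolane diester A4, with the alkene geometry set by anti carbopalladation.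
- In favour: the whole skeleton is assembled in one flask from simple pieces. The later hydrogenation of the exocyclic alkene anti to the C3 substituent uses the same facial argument as step 10.
- Against: C2 is formed with no control of absolute configuration, so A4 is a racemate and a resolution must supply the single enantiomer. The geminal diester must be cut down to one hydroxymethyl group trans to the aryl group, and the dealkoxycarbonylation passes through an enolate allylic to the exocyclic alkene, so the double bond may slip into the ring before C4 is set.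
- Comparison: in step economy this route is the better one (about five or six operations against eleven). In the way C4 is set it is the equal of the chosen plan. Its anionic/palladium cascade has no sensitive cationic intermediate, which is also in its favour. On structure it is weaker, because nothing fixes the absolute configuration; the chosen plan settles that catalytically in step 5 and relays it through C3.

**Alternative 2:** The cut removes C2–C3 and C4–C5, so the oxolane is the adduct of a carbonyl ylide (C2–O1–C5) with a C3=C4 alkene. The alkene is the butenolide A6, whose lactone later releases the benzyl group (hydrogenolysis of its benzylic C–O bond) and the C3 carboxyl group (reduced to CH2OH).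
- Forward step: CsF would strip silicon and chloride from the α-chloro ether A5 to give the non-stabilised ylide, which would add to A6 on the face away from its aryl group to give the bicyclic lactone A7.
- Correction of locants: for the adduct to map onto the target, the aryl-bearing ylide carbon must bond to the α-carbon of A6. The aryl groups of A7 therefore stand at C4 and C8 of the 3,7-dioxabicyclo[3.3.0]octan-2-one; a 4,6-diaryl pattern would be the wrong regioisomer.
- In favour: two C–C bonds and the ring form in one step. The cis ring fusion guarantees the 3,4-cis relation, which is better than relying on the facial selectivity of a hydrogenation. C3 arrives as a carboxyl group, so no protecting group is needed.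
- Against: the only source of absolute configuration is the γ-carbon of A6, which is benzylic and vinylogously α to the lactone carbonyl and would be expected to racemise readily under basic fluoride. Neither the regiochemistry of a non-stabilised ylide nor the placement of the C2 aryl group trans to C3 is secured by the substrates. A5 is moisture-sensitive, and the final hydrogenolysis must distinguish two benzylic C–O bonds.
- Comparison: on structure it is better for C4, and worse for C2 and for the robustness of the chirality source. A concerted cycloaddition is cleaner than an ionic rearrangement, but its selectivities are not addressed. Step economy is about equal once an enantioselective preparation of A6 is counted.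

**Alternative 3:** The cut is the C2–C3 bond, made by insertion of a carbene at C3 into the benzylic C–H bond of an ether.
- Forward step: the Rh2(DOSP)4 enantiomer that delivers the 2S oxolane (DOSP = N-(4-dodecylbenzenesulfonyl)prolinate) would decompose the vinyldiazoacetate A8. The donor–acceptor carbene would insert into the ArCH2–O C–H bond to close the oxolane and give the ester A9, with the benzylidene already on C4.
- In favour: C2 and C3 are set by the catalyst in the ring-forming step. C3 arrives at the ester level (one reduction, no protecting group). The exocyclic alkene would be hydrogenated under the same facial argument as step 10.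
- Against: A8 is a demanding precursor, a trisubstituted vinyl diazoacetate of defined geometry that can cyclise to a pyrazole on standing, and its carbene can close to a cyclopropene or react at the vinylogous position. By analogy with related insertions into benzylic ether C–H bonds, the cis-2,3 product would be expected to be favoured. The trans ester might then have to come from base epimerisation at C3, a carbon allylic to the exocyclic alkene, with the risk of double-bond migration into conjugation.
- Comparison: step economy is better than in the chosen plan if A8 can be reached in four or five steps. On structure it is the equal in how C4 is set and better in carrying no protecting group. On mechanism the chosen plan is more secure: cyclopropanation by a tethered carbene is less demanding than a C–H insertion that must beat the escape routes of a vinyl carbene, and the 2,3-trans relation arises by itself in step 9.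

Key step: step 9

Assumption: the enantiomer of Rh2(PTTL)4 (PTTL = N-phthaloyl-tert-leucinate) in step 5 is the one that gives the (1S,5R,6S) configuration drawn for 9.

## Route

Step 1
Reactants: 1 methyl (E)-3-(3,4,5-trimethoxyphenyl)prop-2-enoate
Product: 2 (E)-3-(3,4,5-trimethoxyphenyl)prop-2-en-1-ol
Conditions: iBu2AlH (2.5 equiv), CH2Cl2, −78 → 0 °C; aq. potassium sodium tartrate
Reagents that add atoms: none
Why: Reduction of a conjugated ester by iBu2AlH is a 1,2-process at low temperature, so the E alkene is untouched and the allylic alcohol should form cleanly; the aryl methyl ethers are inert.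

Step 2
Reactants: 2 (E)-3-(3,4,5-trimethoxyphenyl)prop-2-en-1-ol; 3 2,2,6-trimethyl-4H-1,3-dioxin-4-one
Product: 5 (E)-3-(3,4,5-trimethoxyphenyl)prop-2-en-1-yl 3-oxobutanoate, via acetylketene 4 (not isolated)
Conditions: toluene, 110 °C, acetone distilled off
Reagents that add atoms: none
Why: Thermal retro-hetero-Diels–Alder cleavage of 3 releases acetylketene 4, which acylates the alcohol under neutral conditions (acetoacetylation); no acid or base touches the ionisable cinnamyl system, and 110 °C stays below the range of the Carroll rearrangement.

Step 3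
Reactants: 5 (E)-3-(3,4,5-trimethoxyphenyl)prop-2-en-1-yl 3-oxobutanoate; 6 5-(chloromethyl)-1,2,3-trimethoxybenzene
Product: 7 (E)-3-(3,4,5-trimethoxyphenyl)prop-2-en-1-yl 3-oxo-2-[(3,4,5-trimethoxyphenyl)methyl]butanoate (racemic)
Conditions: K2CO3, NaI (cat.), acetone, 56 °C
Reagents that add atoms: none
Why: C-Alkylation of the stabilised β-keto ester enolate by a benzylic chloride, helped by in situ Finkelstein exchange; one equivalent of 6 and the weak carbonate base should keep dialkylation minor, and the new stereocentre is irrelevant because it becomes the diazo carbon.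

Step 4
Reactants: 7 (E)-3-(3,4,5-trimethoxyphenyl)prop-2-en-1-yl 3-oxo-2-[(3,4,5-trimethoxyphenyl)methyl]butanoate
Product: 8 (E)-3-(3,4,5-trimethoxyphenyl)prop-2-en-1-yl 2-diazo-3-(3,4,5-trimethoxyphenyl)propanoate
Conditions: p-ABSA, DBU, MeCN, 0 °C → rt
Reagents that add atoms: 4-acetamidobenzenesulfonyl azide (p-ABSA), CC(=O)Nc1ccc(cc1)S(=O)(=O)N=[N+]=[N-]
Why: Regitz-type deacylative diazo transfer: the enolate of 7 adds to the sulfonyl azide and the acetyl group leaves as the N-acetyl sulfonamide, giving the α-alkyl-α-diazo ester that a simple ester would not give by direct transfer.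

Step 5
Reactants: 8 (E)-3-(3,4,5-trimethoxyphenyl)prop-2-en-1-yl 2-diazo-3-(3,4,5-trimethoxyphenyl)propanoate
Product: 9 (1S,5R,6S)-6-(3,4,5-trimethoxyphenyl)-1-[(3,4,5-trimethoxyphenyl)methyl]-3-oxabicyclo[3.1.0]hexan-2-one (aryl exo)
Conditions: Rh2(PTTL)4 (1 mol%, single enantiomer chosen for (1S,5R,6S)-9), CH2Cl2, −40 °C, slow addition of 8
Reagents that add atoms: none
Why: Intramolecular cyclopropanation of an allylic α-alkyl-α-diazo ester by the rhodium carbene; the E alkene geometry is transferred stereospecifically (aryl trans to the ring CH2O, hence exo), the five-membered tether enforces the cis fusion, and the chiral carboxylate ligand sphere selects the alkene face, so C1, C5 and C6 are set together. Bulky carboxylate ligands and low temperature are the known means of holding back 1,2-hydride shift in such carbenes.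

Step 6
Reactants: 9 (1S,5R,6S)-6-(3,4,5-trimethoxyphenyl)-1-[(3,4,5-trimethoxyphenyl)methyl]-3-oxabicyclo[3.1.0]hexan-2-one
Product: 10 (1S,2R,3S)-2-(hydroxymethyl)-N-methoxy-N-methyl-3-(3,4,5-trimethoxyphenyl)-1-[(3,4,5-trimethoxyphenyl)methyl]cyclopropane-1-carboxamide
Conditions: MeNHOMe, AlMe3, CH2Cl2, 0 °C → rt; aq. potassium sodium tartrate
Reagents that add atoms: N,O-dimethylhydroxylamine, CNOC
Why: Aminolysis of the lactone by the aluminium amide Me2AlN(OMe)Me (Weinreb amide formation); opening of cyclopropane-fused butyrolactones with a fully substituted α-carbon by aluminium amides is established practice, and it differentiates the two oxygenated carbons without selective protection. No stereocentre is touched.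

Step 7
Reactants: 10 (1S,2R,3S)-2-(hydroxymethyl)-N-methoxy-N-methyl-3-(3,4,5-trimethoxyphenyl)-1-[(3,4,5-trimethoxyphenyl)methyl]cyclopropane-1-carboxamide
Product: 11 (1S,2R,3S)-2-{[tert-butyl(diphenyl)silyl]oxymethyl}-N-methoxy-N-methyl-3-(3,4,5-trimethoxyphenyl)-1-[(3,4,5-trimethoxyphenyl)methyl]cyclopropane-1-carboxamide
Conditions: TBDPSCl, imidazole, DMAP (cat.), CH2Cl2, 0 °C → rt (crude 10 used at once)
Reagents that add atoms: tert-butyl(chloro)diphenylsilane (TBDPSCl), CC(C)(C)[Si](Cl)(c1ccccc1)c1ccccc1
Why: Standard silylation of a primary alcohol; the tert-butyldiphenylsilyl group is chosen because it withstands the Lewis acid of step 9 better than smaller silyl groups and gives a large shield beside C4 for step 10, and immediate silylation prevents relactonisation of 10.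

Step 8
Reactants: 11 (1S,2R,3S)-2-{[tert-butyl(diphenyl)silyl]oxymethyl}-N-methoxy-N-methyl-3-(3,4,5-trimethoxyphenyl)-1-[(3,4,5-trimethoxyphenyl)methyl]cyclopropane-1-carboxamide
Product: 12 (1S,2R,3S)-2-{[tert-butyl(diphenyl)silyl]oxymethyl}-3-(3,4,5-trimethoxyphenyl)-1-[(3,4,5-trimethoxyphenyl)methyl]cyclopropane-1-carbaldehyde (formyl cis to CH2OSi, aryl trans to both)
Conditions: iBu2AlH (1.5 equiv), THF, −78 °C; aq. potassium sodium tartrate
Reagents that add atoms: none
Why: Reduction of the N-methoxy-N-methyl amide stops at the chelated aluminium hemiaminal, which releases the aldehyde only on work-up; the formyl group sits on a quaternary carbon, so no epimerisation is possible.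

Step 9
Reactants: 12 (1S,2R,3S)-2-{[tert-butyl(diphenyl)silyl]oxymethyl}-3-(3,4,5-trimethoxyphenyl)-1-[(3,4,5-trimethoxyphenyl)methyl]cyclopropane-1-carbaldehyde
Product: 13 (2S,3R)-3-{[tert-butyl(diphenyl)silyl]oxymethyl}-2-(3,4,5-trimethoxyphenyl)-4-[(3,4,5-trimethoxyphenyl)methyl]-2,3-dihydrofuran (2,3-trans)
Conditions: Sc(OTf)3 (10 mol%), CH2Cl2, 0 °C → rt; Et3N quench before concentration
Reagents that add atoms: none
Why: Lewis-acid-catalysed Cloke–Wilson rearrangement of a donor–acceptor cyclopropane: Sc(OTf)3 binds the formyl oxygen of 12, the C2–C4 bond heterolyses to a benzylic cation at C2 (stabilised by the trimethoxyphenyl ring) and a scandium enolate over C4–C5, and the enolate oxygen then bonds to C2, forming O1–C2 and the 2,3-dihydrofuran with release of the cyclopropane strain. The closest known reaction type is the Lewis or Brønsted acid promoted ring expansion of 2-aryl cyclopropyl ketones and aldehydes to 2,3-dihydrofurans. Ring closure: formally the oxygen displaces C4 from C2 in a 5-endo-tet sense, which cannot be concerted because the tethered oxygen cannot reach the rear of the C2–C4 bond; the reaction therefore runs by ionisation and recombination, a five-membered closure of an oxygen nucleophile onto a planar cation without that stereoelectronic barrier, whereas closure through carbon only returns the cyclopropane. C3 takes no part in bond breaking and keeps the R configuration installed in step 5. C2 is planar in the intermediate and is set on closure: the aryl group takes the face away from the neighbouring CH2OSi group, and because the benzylic C–O bond can ionise again under the catalyst the trans isomer is also the one favoured by equilibration. The selectivities needed are cleavage of C2–C4 and not C3–C4 (C2 carries the cation-stabilising aryl group, C3 only an inductively withdrawing silyloxymethyl group), closure through oxygen, and survival of the silyl and enol ethers (robust silyl group, catalytic mild Lewis acid, amine quench). The quaternary C4 bears no hydrogen, so the aldehyde cannot enolise and the zwitterion cannot be lost by deprotonation at that carbon.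

Step 10
Reactants: 13 (2S,3R)-3-{[tert-butyl(diphenyl)silyl]oxymethyl}-2-(3,4,5-trimethoxyphenyl)-4-[(3,4,5-trimethoxyphenyl)methyl]-2,3-dihydrofuran
Product: 14 (2S,3R,4R)-3-{[tert-butyl(diphenyl)silyl]oxymethyl}-2-(3,4,5-trimethoxyphenyl)-4-[(3,4,5-trimethoxyphenyl)methyl]oxolane
Conditions: H2 (1 atm), 10% Pd/C, Et3N (1 vol%), EtOAc, rt
Reagents that add atoms: none
Why: Heterogeneous syn hydrogenation of the trisubstituted enol ether from the face opposite the CH2OSi group on C3, which sits directly beside C4 (the C2 aryl group is one atom further away and can lie pseudo-equatorial), should place the benzyl group cis to the silyloxymethyl group and set C4 as R. The trace of amine is there to suppress hydrogenolysis of the benzylic O1–C2 bond and acid-induced reactions of the enol ether.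

Step 11
Reactants: 14 (2S,3R,4R)-3-{[tert-butyl(diphenyl)silyl]oxymethyl}-2-(3,4,5-trimethoxyphenyl)-4-[(3,4,5-trimethoxyphenyl)methyl]oxolane
Product: 15 [(2S,3R,4R)-2-(3,4,5-trimethoxyphenyl)-4-[(3,4,5-trimethoxyphenyl)methyl]oxolan-3-yl]methanol
Conditions: Bu4NF, THF, 0 °C → rt
Reagents that add atoms: none
Why: Fluoride-induced desilylation driven by the Si–F bond; no stereocentre and no ether of the molecule is at risk under these mildly basic conditions.

## Compound list

1 | methyl (E)-3-(3,4,5-trimethoxyphenyl)prop-2-enoate | COc1cc(/C=C/C(=O)OC)cc(OC)c1OC | starting material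
2 | (E)-3-(3,4,5-trimethoxyphenyl)prop-2-en-1-ol | COc1cc(/C=C/CO)cc(OC)c1OC | intermediate
3 | 2,2,6-trimethyl-4H-1,3-dioxin-4-one | CC1=CC(=O)OC(C)(C)O1 | starting material
4 | acetylketene | CC(=O)C=C=O | intermediate (not isolated)
5 | (E)-3-(3,4,5-trimethoxyphenyl)prop-2-en-1-yl 3-oxobutanoate | COc1cc(/C=C/COC(=O)CC(C)=O)cc(OC)c1OC | intermediate
6 | 5-(chloromethyl)-1,2,3-trimethoxybenzene | COc1cc(CCl)cc(OC)c1OC | starting material
7 | (E)-3-(3,4,5-trimethoxyphenyl)prop-2-en-1-yl 3-oxo-2-[(3,4,5-trimethoxyphenyl)methyl]butanoate (racemic) | COc1cc(/C=C/COC(=O)C(Cc2cc(OC)c(OC)c(OC)c2)C(C)=O)cc(OC)c1OC | intermediate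
8 | (E)-3-(3,4,5-trimethoxyphenyl)prop-2-en-1-yl 2-diazo-3-(3,4,5-trimethoxyphenyl)propanoate | COc1cc(/C=C/COC(=O)C(=[N+]=[N-])Cc2cc(OC)c(OC)c(OC)c2)cc(OC)c1OC | intermediate
9 | (1S,5R,6S)-6-(3,4,5-trimethoxyphenyl)-1-[(3,4,5-trimethoxyphenyl)methyl]-3-oxabicyclo[3.1.0]hexan-2-one | O=C1[C@]2(Cc3cc(OC)c(OC)c(OC)c3)[C@H](CO1)[C@H]2c4cc(OC)c(OC)c(OC)c4 | intermediate
10 | (1S,2R,3S)-2-(hydroxymethyl)-N-methoxy-N-methyl-3-(3,4,5-trimethoxyphenyl)-1-[(3,4,5-trimethoxyphenyl)methyl]cyclopropane-1-carboxamide | CON(C)C(=O)[C@]1(Cc2cc(OC)c(OC)c(OC)c2)[C@H](CO)[C@H]1c3cc(OC)c(OC)c(OC)c3 | intermediate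
11 | (1S,2R,3S)-2-{[tert-butyl(diphenyl)silyl]oxymethyl}-N-methoxy-N-methyl-3-(3,4,5-trimethoxyphenyl)-1-[(3,4,5-trimethoxyphenyl)methyl]cyclopropane-1-carboxamide | CON(C)C(=O)[C@]1(Cc2cc(OC)c(OC)c(OC)c2)[C@H](CO[Si](c3ccccc3)(c4ccccc4)C(C)(C)C)[C@H]1c5cc(OC)c(OC)c(OC)c5 | intermediate
12 | (1S,2R,3S)-2-{[tert-butyl(diphenyl)silyl]oxymethyl}-3-(3,4,5-trimethoxyphenyl)-1-[(3,4,5-trimethoxyphenyl)methyl]cyclopropane-1-carbaldehyde | O=C[C@]1(Cc2cc(OC)c(OC)c(OC)c2)[C@H](CO[Si](c3ccccc3)(c4ccccc4)C(C)(C)C)[C@H]1c5cc(OC)c(OC)c(OC)c5 | intermediate
13 | (2S,3R)-3-{[tert-butyl(diphenyl)silyl]oxymethyl}-2-(3,4,5-trimethoxyphenyl)-4-[(3,4,5-trimethoxyphenyl)methyl]-2,3-dihydrofuran | COc1cc(CC2=CO[C@H](c3cc(OC)c(OC)c(OC)c3)[C@H]2CO[Si](c4ccccc4)(c5ccccc5)C(C)(C)C)cc(OC)c1OC | intermediate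
14 | (2S,3R,4R)-3-{[tert-butyl(diphenyl)silyl]oxymethyl}-2-(3,4,5-trimethoxyphenyl)-4-[(3,4,5-trimethoxyphenyl)methyl]oxolane | COc1cc(C[C@H]2CO[C@H](c3cc(OC)c(OC)c(OC)c3)[C@H]2CO[Si](c4ccccc4)(c5ccccc5)C(C)(C)C)cc(OC)c1OC | intermediate
15 | [(2S,3R,4R)-2-(3,4,5-trimethoxyphenyl)-4-[(3,4,5-trimethoxyphenyl)methyl]oxolan-3-yl]methanol | COc1cc(C[C@H]2CO[C@H](c3cc(OC)c(OC)c(OC)c3)[C@H]2CO)cc(OC)c1OC | target

## Step count and least certain steps

Total step count: 11. Longest linear sequence: 11 steps (1 to 15); 3 and 6 enter as purchased materials.

**Step 9 (key step).**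
- What may go wrong: ionisation may be slow, because a single formyl group is a modest acceptor and the two meta-methoxy groups temper the donor. Once formed, the zwitterion may lose a proton from C3 to give an open-chain unsaturated aldehyde. The activated formyl group may be attacked by the electron-rich benzyl ring (Friedel–Crafts). The enol ether may hydrate or oligomerise while the acid is present.
- Fallback, from 12 back to 13: the ring opening is run with water as external nucleophile (Sc(OTf)3 or TsOH·H2O, wet MeCN). Capture of the benzylic cation by water and hydration of any 13 already formed both converge on the acid-stable lactol (4R,5S)-4-{[tert-butyl(diphenyl)silyl]oxymethyl}-5-(3,4,5-trimethoxyphenyl)-3-[(3,4,5-trimethoxyphenyl)methyl]oxolan-2-ol F1, with the 2,3-trans relation expected from equilibration through the benzylic cation. F1 is then dehydrated under basic conditions (MsCl, Et3N, CH2Cl2; anomeric mesylate, elimination towards C4) to 13, which in this way never meets acid.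

**Step 5.**
- What may go wrong: 1,2-hydride shift within the carbene (the migrating hydrogens are benzylic) may outrun cyclopropanation, because the ester must first rotate into its s-cis arrangement before the alkene can be reached; this would give the conjugated (Z)-enoate. Carbene dimerisation and incomplete enantioselection are further risks.
- Fallback, from 5 back to 9: the β-hydrogens are removed from the carbene and the benzyl group is added afterwards. Diazo transfer to 5 (p-ABSA, Et3N, MeCN) gives (E)-3-(3,4,5-trimethoxyphenyl)prop-2-en-1-yl 2-diazo-3-oxobutanoate F2. LiOH in aqueous MeCN removes the acetyl group to give (E)-3-(3,4,5-trimethoxyphenyl)prop-2-en-1-yl diazoacetate F3. Cyclisation with Rh2(4R-MPPIM)4 (MPPIM = methyl 1-(3-phenylpropanoyl)-2-oxoimidazolidine-4-carboxylate), or its enantiomer as the required sense dictates, in CH2Cl2 at 40 °C gives (1S,5R,6R)-6-(3,4,5-trimethoxyphenyl)-3-oxabicyclo[3.1.0]hexan-2-one F4. Deprotonation with LiN(iPr)2 (THF, −78 °C) and alkylation with 6 benzylates the bridgehead α-carbon, where the cis ring fusion allows only retention, and gives 9.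

**Step 10.**
- What may go wrong: poor facial selectivity if the C2 aryl group shields its face as strongly as the C3 substituent shields the other, or hydrogenolysis of the benzylic O1–C2 bond.
- Fallback, from 13 back to 14: C4 is set by kinetic protonation, not by hydrogen delivery. Oxidation of the enol ether with pyridinium chlorochromate [C5H5NH][CrO3Cl] (CH2Cl2) gives (4R,5S)-4-{[tert-butyl(diphenyl)silyl]oxymethyl}-5-(3,4,5-trimethoxyphenyl)-3-[(3,4,5-trimethoxyphenyl)methyl]oxolan-2-one F5 as a mixture at C3. Enolisation with LiN(iPr)2 at −78 °C and quenching with a bulky proton donor (2,6-di-tert-butyl-4-methylphenol), which approaches anti to the β-substituent, gives the cis lactone (3R,4R,5S)-4-{[tert-butyl(diphenyl)silyl]oxymethyl}-5-(3,4,5-trimethoxyphenyl)-3-[(3,4,5-trimethoxyphenyl)methyl]oxolan-2-one F6. iBu2AlH (−78 °C) gives the lactol (3R,4R,5S)-4-{[tert-butyl(diphenyl)silyl]oxymethyl}-5-(3,4,5-trimethoxyphenyl)-3-[(3,4,5-trimethoxyphenyl)methyl]oxolan-2-ol F7, and Et3SiH with BF3·OEt2 (CH2Cl2, −78 °C) removes the anomeric hydroxyl group to give 14.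

**Step 6.**
- What may go wrong: slow aminolysis at a carbonyl flanked by a quaternary carbon, and relactonisation of 10 with loss of the amine during handling.
- Fallback, from 9 back to 12: LiAlH4 (THF, 0 °C) gives [(1S,2R,3S)-3-(3,4,5-trimethoxyphenyl)-1-[(3,4,5-trimethoxyphenyl)methyl]cyclopropane-1,2-diyl]dimethanol F8. One equivalent of TBDPSCl with imidazole at −20 °C should silylate the less hindered hydroxymethyl group (on the CH carbon, not the neopentyl-type one) to give [(1S,2R,3S)-2-{[tert-butyl(diphenyl)silyl]oxymethyl}-3-(3,4,5-trimethoxyphenyl)-1-[(3,4,5-trimethoxyphenyl)methyl]cyclopropyl]methanol F9. Dess–Martin periodinane (NaHCO3, CH2Cl2) then gives 12.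

## Further compounds

F1 | step 9 | (4R,5S)-4-{[tert-butyl(diphenyl)silyl]oxymethyl}-5-(3,4,5-trimethoxyphenyl)-3-[(3,4,5-trimethoxyphenyl)methyl]oxolan-2-ol (epimers at C2 and C3) | COc1cc(CC2C(O)O[C@H](c3cc(OC)c(OC)c(OC)c3)[C@H]2CO[Si](c4ccccc4)(c5ccccc5)C(C)(C)C)cc(OC)c1OC
F2 | step 5 | (E)-3-(3,4,5-trimethoxyphenyl)prop-2-en-1-yl 2-diazo-3-oxobutanoate | COc1cc(/C=C/COC(=O)C(=[N+]=[N-])C(C)=O)cc(OC)c1OC
F3 | step 5 | (E)-3-(3,4,5-trimethoxyphenyl)prop-2-en-1-yl diazoacetate | COc1cc(/C=C/COC(=O)C=[N+]=[N-])cc(OC)c1OC
F4 | step 5 | (1S,5R,6R)-6-(3,4,5-trimethoxyphenyl)-3-oxabicyclo[3.1.0]hexan-2-one | O=C1[C@@H]2[C@H](CO1)[C@H]2c3cc(OC)c(OC)c(OC)c3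
F5 | step 10 | (4R,5S)-4-{[tert-butyl(diphenyl)silyl]oxymethyl}-5-(3,4,5-trimethoxyphenyl)-3-[(3,4,5-trimethoxyphenyl)methyl]oxolan-2-one (epimers at C3) | COc1cc(CC2C(=O)O[C@H](c3cc(OC)c(OC)c(OC)c3)[C@H]2CO[Si](c4ccccc4)(c5ccccc5)C(C)(C)C)cc(OC)c1OC
F6 | step 10 | (3R,4R,5S)-4-{[tert-butyl(diphenyl)silyl]oxymethyl}-5-(3,4,5-trimethoxyphenyl)-3-[(3,4,5-trimethoxyphenyl)methyl]oxolan-2-one | COc1cc(C[C@H]2C(=O)O[C@H](c3cc(OC)c(OC)c(OC)c3)[C@H]2CO[Si](c4ccccc4)(c5ccccc5)C(C)(C)C)cc(OC)c1OC
F7 | step 10 | (3R,4R,5S)-4-{[tert-butyl(diphenyl)silyl]oxymethyl}-5-(3,4,5-trimethoxyphenyl)-3-[(3,4,5-trimethoxyphenyl)methyl]oxolan-2-ol (anomers) | COc1cc(C[C@H]2C(O)O[C@H](c3cc(OC)c(OC)c(OC)c3)[C@H]2CO[Si](c4ccccc4)(c5ccccc5)C(C)(C)C)cc(OC)c1OC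
F8 | step 6 | [(1S,2R,3S)-3-(3,4,5-trimethoxyphenyl)-1-[(3,4,5-trimethoxyphenyl)methyl]cyclopropane-1,2-diyl]dimethanol | OC[C@]1(Cc2cc(OC)c(OC)c(OC)c2)[C@H](CO)[C@H]1c3cc(OC)c(OC)c(OC)c3
F9 | step 6 | [(1S,2R,3S)-2-{[tert-butyl(diphenyl)silyl]oxymethyl}-3-(3,4,5-trimethoxyphenyl)-1-[(3,4,5-trimethoxyphenyl)methyl]cyclopropyl]methanol | OC[C@]1(Cc2cc(OC)c(OC)c(OC)c2)[C@H](CO[Si](c3ccccc3)(c4ccccc4)C(C)(C)C)[C@H]1c5cc(OC)c(OC)c(OC)c5
A1 | alternative 1 | diethyl 2-[(3,4,5-trimethoxyphenyl)methylidene]propanedioate | CCOC(=O)C(=Cc1cc(OC)c(OC)c(OC)c1)C(=O)OCC
A2 | alternative 1 | prop-2-yn-1-ol | C#CCO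
A3 | alternative 1 | 5-iodo-1,2,3-trimethoxybenzene | COc1cc(I)cc(OC)c1OC
A4 | alternative 1 | diethyl (2R,4Z)-2-(3,4,5-trimethoxyphenyl)-4-[(3,4,5-trimethoxyphenyl)methylidene]oxolane-3,3-dicarboxylate (needed antipode of the racemate) | COc1cc(/C=C2\CO[C@H](c3cc(OC)c(OC)c(OC)c3)C2(C(=O)OCC)C(=O)OCC)cc(OC)c1OC
A5 | alternative 2 | 5-{chloro[(trimethylsilyl)methoxy]methyl}-1,2,3-trimethoxybenzene | COc1cc(C(Cl)OC[Si](C)(C)C)cc(OC)c1OC
A6 | alternative 2 | (5S)-5-(3,4,5-trimethoxyphenyl)furan-2(5H)-one | COc1cc([C@@H]2C=CC(=O)O2)cc(OC)c1OC
A7 | alternative 2 | (1S,4S,5R,8S)-4,8-bis(3,4,5-trimethoxyphenyl)-3,7-dioxabicyclo[3.3.0]octan-2-one (cis-fused) | COc1cc([C@@H]3[C@H]2CO[C@H](c4cc(OC)c(OC)c(OC)c4)[C@H]2C(=O)O3)cc(OC)c1OC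
A8 | alternative 3 | methyl (3Z)-2-diazo-4-(3,4,5-trimethoxyphenyl)-3-{[(3,4,5-trimethoxyphenyl)methoxy]methyl}but-3-enoate | COC(=O)C(=[N+]=[N-])/C(COCc1cc(OC)c(OC)c(OC)c1)=C/c1cc(OC)c(OC)c(OC)c1
A9 | alternative 3 | methyl (2S,3S,4Z)-2-(3,4,5-trimethoxyphenyl)-4-[(3,4,5-trimethoxyphenyl)methylidene]oxolane-3-carboxylate | COc1cc(/C=C2\CO[C@H](c3cc(OC)c(OC)c(OC)c3)[C@H]2C(=O)OC)cc(OC)c1OC
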